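The benzo ring of the isoquinoline (C4a, C5, C6, C7, C8, C8a) is cut at C8–C8a and C5–C4a. Its substituents run in sequence: oxygen on C8, naphthyl on C7, hydrogen on C6 and C5, and carbon chains on C4a and C8a. This pattern matches a 2-naphthyl-1-methoxy-1-silyloxybutadiene joined to an acetyl alkyne bearing a ketal-masked acetonyl group. One thermal [4+2] addition, followed by loss of methanol and of the silyl group, gives the fully substituted salicyl ketone. The C7–C1' axis becomes crowded only on aromatisation. The two ketone arms (future C1 and C4–C3) then close the pyridine ring with an ammonia source.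

Key step: step 9

Assumption: the SMILES fixes no configuration at the C7–C1' biaryl axis, so the target is made as the racemic mixture of atropisomers and no stereocentre has to be set; pent-4-yn-2-one is taken as purchasable and is used fresh.

Step 1
Reactants: 1 N,N-diethyl-2-methoxybenzamide; 2 3-bromo-2-methylprop-1-ene (methallyl bromide)
Product: 5 N,N-diethyl-2-methoxy-6-(2-methylprop-2-en-1-yl)benzamide, via ortho-lithiated amide 3 (not isolated), via arylmagnesium bromide 4 (not isolated)
Conditions: s-BuLi, TMEDA, THF, −78 °C; MgBr2·OEt2, −78 → 0 °C; 2, −78 °C → rt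
Reagents that add atoms: none
Why: Directed ortho-metalation, in which the tertiary amide outranks the methoxy group as director so that lithiation occurs at C6, and exchange to the softer magnesium species lets the allylation with 2 proceed without attack on the amide or proton transfer.

Step 2
Reactants: 5 N,N-diethyl-2-methoxy-6-(2-methylprop-2-en-1-yl)benzamide
Product: 7 8-methoxy-3-methylnaphthalen-1-ol, via lithium naphtholate 6 (not isolated)
Conditions: LiN(i-Pr)2 (2.2 equiv), THF, −78 °C → rt; 1 M HCl work-up
Reagents that add atoms: none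
Why: Anionic annulation of an ortho-allylbenzamide, in which deprotonation of the benzylic/allylic CH2 gives a delocalised carbanion whose terminal carbon acylates intramolecularly on the amide (six-membered ring, loss of diethylamide) and the ketone formed tautomerises to the naphtholate, so the naphthalene arrives at the right oxidation level with no surplus carbon.

Step 3
Reactants: 7 8-methoxy-3-methylnaphthalen-1-ol
Product: 8 1,8-dimethoxy-3-methylnaphthalene
Conditions: MeI, K2CO3, DMF, rt
Reagents that add atoms: iodomethane, CI
Why: Williamson ether synthesis on the peri-hydrogen-bonded naphthol, for which a polar aprotic solvent and excess iodomethane should suffice.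

Step 4
Reactants: 8 1,8-dimethoxy-3-methylnaphthalene
Product: 9 1-bromo-4,5-dimethoxy-2-methylnaphthalene
Conditions: NBS (1.0 equiv), MeCN, 0 °C, dark
Reagents that add atoms: N-bromosuccinimide, O=C1CCC(=O)N1Br
Why: Electrophilic aromatic bromination, in which C4 of 8 is para to the C1 methoxy group and ortho to the methyl group and is therefore the most activated open position, while the polar medium and exclusion of light suppress benzylic bromination.

Step 5
Reactants: 9 1-bromo-4,5-dimethoxy-2-methylnaphthalene; 10 methyl (Z)-2-bromobut-2-enoate (the E isomer or a mixture serves equally)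
Product: 13 methyl (E)-2-(4,5-dimethoxy-2-methylnaphthalen-1-yl)but-2-enoate, via naphthyllithium 11 (not isolated), via naphthylzinc chloride 12 (not isolated)
Conditions: n-BuLi, THF, −78 °C; ZnCl2 (THF), −78 °C → rt; 10, Pd(OAc)2 (2 mol %), SPhos (4 mol %), THF, 50 °C
Reagents that add atoms: none
Why: Negishi coupling, in which the activated α-bromoenoate adds readily to zerovalent palladium, the arylzinc transmetalates despite its two flanking groups, and the bulky biarylphosphine promotes reductive elimination with retention of an alkene geometry that step 6 erases anyway.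

Step 6
Reactants: 13 methyl (E)-2-(4,5-dimethoxy-2-methylnaphthalen-1-yl)but-2-enoate
Product: 15 [1-methoxy-2-(4,5-dimethoxy-2-methylnaphthalen-1-yl)buta-1,3-dienyl]oxy-trimethylsilane (E/Z mixture at the ketene acetal), via lithium dienolate 14 (not isolated)
Conditions: LiN(i-Pr)2, THF–DMPU, −78 °C; TMSCl, −78 °C → rt; pentane, filtration under argon, concentration (no aqueous work-up), used crude
Reagents that add atoms: chlorotrimethylsilane, C[Si](C)(C)Cl
Why: Kinetic γ-deprotonation of an α,β-unsaturated ester to its extended dienolate followed by O-silylation (vinylketene silyl acetal formation), with DMPU and the bulky α-substituent disfavouring conjugate addition of the amide base and the hard silyl chloride trapping on oxygen.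

Step 7
Reactants: 16 pent-4-yn-2-one
Product: 17 2-methyl-2-(prop-2-yn-1-yl)-1,3-dioxolane
Conditions: TMSOCH2CH2OTMS, TMSOTf (2 mol %), CH2Cl2, −78 → −20 °C; pyridine quench
Reagents that add atoms: 1,2-bis(trimethylsilyloxy)ethane, C[Si](C)(C)OCCO[Si](C)(C)C
Why: Noyori ketalisation, whose aprotic low-temperature conditions form the dioxolane irreversibly without the hot protic acid that would isomerise the β,γ-alkynyl ketone to an allenyl ketone or a furan.

Step 8
Reactants: 17 2-methyl-2-(prop-2-yn-1-yl)-1,3-dioxolane; 18 N-methoxy-N-methylacetamide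
Product: 21 5-(2-methyl-1,3-dioxolan-2-yl)pent-3-yn-2-one, via lithium acetylide 19 (not isolated), via lithium hemiaminal alkoxide 20 (not isolated)
Conditions: n-BuLi, THF, −78 °C; 18, −78 → −20 °C; AcOH (THF), −78 °C, then cold water
Reagents that add atoms: none
Why: Weinreb ketone synthesis, in which the acetylide adds once to give a chelated tetrahedral adduct that survives until the cold acetic acid quench, so the base-sensitive ynone never meets acetylide or unprotonated amine and the dioxolane is not endangered.

Step 9
Reactants: 15 [1-methoxy-2-(4,5-dimethoxy-2-methylnaphthalen-1-yl)buta-1,3-dienyl]oxy-trimethylsilane; 21 5-(2-methyl-1,3-dioxolan-2-yl)pent-3-yn-2-one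
Product: 24 1-[2-hydroxy-3-(4,5-dimethoxy-2-methylnaphthalen-1-yl)-6-[(2-methyl-1,3-dioxolan-2-yl)methyl]phenyl]ethanone, via cyclohexadiene adduct 22 (not isolated), via aryl trimethylsilyl ether 23 (not isolated)
Conditions: 21 (1.5 equiv), toluene (degassed, base-washed sealed tube), 80 → 110 °C; then PPTS (10 mol %), THF–H2O (10:1), rt
Reagents that add atoms: none
Why: Normal-electron-demand Diels–Alder reaction: the two oxygen donors on the acetal carbon of 15 raise the diene HOMO and concentrate it on the unsubstituted CH2 terminus, so a concerted but strongly asynchronous [4+2] addition begins with C5–C4a bonding at the β-carbon of ynone 21 and ends with C8–C8a bonding at the acetyl-bearing carbon. The closest known reaction type is the cycloaddition of 1-alkoxy-1-silyloxybuta-1,3-dienes with acetylenic ketones and esters, which gives salicyl ketones and salicylates after elimination. The single new ring, the six-membered carbocycle C4a–C5–C6–C7–C8–C8a, is closed intermolecularly by suprafacial addition across the s-cis diene; the doubly allylic mixed ketal of 22 then ionises under mild acid and loses methanol together with a C5 proton to give 23, whose aryl O–Si bond is hydrolysed to the chelated phenol 24. No stereocentre is retained, because the C8 ketal centre of 22 vanishes on aromatisation and the C7–C1' axis forms as a racemate. The selectivity needed is orientation, which the matched polarisation of both partners secures, while the naphthyl group on the α-carbon of the ketene acetal blocks competing [2+2] and α-Michael pathways at that carbon. Chemoselectivity of the work-up rests on the much faster ionisation of the silyl methyl ketal compared with the dioxolane, which PPTS at room temperature should leave intact.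

Step 10
Reactants: 24 1-[2-hydroxy-3-(4,5-dimethoxy-2-methylnaphthalen-1-yl)-6-[(2-methyl-1,3-dioxolan-2-yl)methyl]phenyl]ethanone
Product: 25 1-[2-methoxy-3-(4,5-dimethoxy-2-methylnaphthalen-1-yl)-6-[(2-methyl-1,3-dioxolan-2-yl)methyl]phenyl]ethanone
Conditions: MeI, Cs2CO3, DMF, rt → 40 °C
Reagents that add atoms: iodomethane, CI
Why: Williamson ether synthesis, in which the caesium phenoxide of the chelated, flanked phenol is alkylated by iodomethane while the ketal keeps the second carbonyl masked, so no intramolecular aldol reaction can compete under base.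

Step 11
Reactants: 25 1-[2-methoxy-3-(4,5-dimethoxy-2-methylnaphthalen-1-yl)-6-[(2-methyl-1,3-dioxolan-2-yl)methyl]phenyl]ethanone
Product: 27 7-(4,5-dimethoxy-2-methylnaphthalen-1-yl)-8-methoxy-1,3-dimethylisoquinoline (target; racemic about the C7–C1' axis), via 1,5-diketone 26 (not isolated)
Conditions: NH4OAc (10 equiv), AcOH–H2O (4:1), 90 °C
Reagents that add atoms: ammonium acetate, CC(=O)[O-].[NH4+]
Why: Acidic ketal hydrolysis releases the 1,5-diketone, which condenses with ammonia through its 2-benzopyrylium form in the classical 1,5-dicarbonyl pyridine synthesis, the buffered acidic medium suppressing base-induced aldol closure to a naphthol and the benzene ring supplying the unsaturation so that no oxidant is needed.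

Compound list
1 | N,N-diethyl-2-methoxybenzamide | CCN(CC)C(=O)c1ccccc1OC | starting material
2 | 3-bromo-2-methylprop-1-ene | C=C(C)CBr | starting material
3 | [2-(diethylcarbamoyl)-3-methoxyphenyl]lithium | CCN(CC)C(=O)c1c([Li])cccc1OC | intermediate
4 | bromo[2-(diethylcarbamoyl)-3-methoxyphenyl]magnesium | CCN(CC)C(=O)c1c([Mg]Br)cccc1OC | intermediate
5 | N,N-diethyl-2-methoxy-6-(2-methylprop-2-en-1-yl)benzamide | CCN(CC)C(=O)c1c(CC(C)=C)cccc1OC | intermediate
6 | lithium 8-methoxy-3-methylnaphthalen-1-olate | COc1cccc2cc(C)cc([O-])c12.[Li+] | intermediate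
7 | 8-methoxy-3-methylnaphthalen-1-ol | COc1cccc2cc(C)cc(O)c12 | intermediate
8 | 1,8-dimethoxy-3-methylnaphthalene | COc1cccc2cc(C)cc(OC)c12 | intermediate
9 | 1-bromo-4,5-dimethoxy-2-methylnaphthalene | Brc1c(C)cc(OC)c2c(OC)cccc12 | intermediate
10 | methyl (Z)-2-bromobut-2-enoate | C/C=C(\Br)C(=O)OC | starting material
11 | (4,5-dimethoxy-2-methylnaphthalen-1-yl)lithium | [Li]c1c(C)cc(OC)c2c(OC)cccc12 | intermediate
12 | chloro(4,5-dimethoxy-2-methylnaphthalen-1-yl)zinc | Cl[Zn]c1c(C)cc(OC)c2c(OC)cccc12 | intermediate
13 | methyl (E)-2-(4,5-dimethoxy-2-methylnaphthalen-1-yl)but-2-enoate | C/C=C(/C(=O)OC)c1c(C)cc(OC)c2c(OC)cccc12 | intermediate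
14 | lithium 1-methoxy-2-(4,5-dimethoxy-2-methylnaphthalen-1-yl)buta-1,3-dien-1-olate | C=CC(=C(OC)[O-])c1c(C)cc(OC)c2c(OC)cccc12.[Li+] | intermediate
15 | [1-methoxy-2-(4,5-dimethoxy-2-methylnaphthalen-1-yl)buta-1,3-dienyl]oxy-trimethylsilane (E/Z mixture, both isomers react alike) | C=CC(=C(OC)O[Si](C)(C)C)c1c(C)cc(OC)c2c(OC)cccc12 | intermediate
16 | pent-4-yn-2-one | CC(=O)CC#C | starting material
17 | 2-methyl-2-(prop-2-yn-1-yl)-1,3-dioxolane | C#CCC1(C)OCCO1 | intermediate
18 | N-methoxy-N-methylacetamide | CC(=O)N(C)OC | starting material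
19 | [3-(2-methyl-1,3-dioxolan-2-yl)prop-1-yn-1-yl]lithium | [Li]C#CCC1(C)OCCO1 | intermediate
20 | lithium 2-[methoxy(methyl)amino]-5-(2-methyl-1,3-dioxolan-2-yl)pent-3-yn-2-olate (racemic) | CC([O-])(N(C)OC)C#CCC1(C)OCCO1.[Li+] | intermediate
21 | 5-(2-methyl-1,3-dioxolan-2-yl)pent-3-yn-2-one | CC(=O)C#CCC1(C)OCCO1 | intermediate
22 | 1-[5-(4,5-dimethoxy-2-methylnaphthalen-1-yl)-6-methoxy-2-[(2-methyl-1,3-dioxolan-2-yl)methyl]-6-(trimethylsilyloxy)cyclohexa-1,4-dien-1-yl]ethanone (racemic) | CC(=O)C1=C(CC2(C)OCCO2)CC=C(c2c(C)cc(OC)c3c(OC)cccc23)C1(OC)O[Si](C)(C)C | intermediate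
23 | 1-[3-(4,5-dimethoxy-2-methylnaphthalen-1-yl)-6-[(2-methyl-1,3-dioxolan-2-yl)methyl]-2-(trimethylsilyloxy)phenyl]ethanone | CC(=O)c1c(O[Si](C)(C)C)c(-c2c(C)cc(OC)c3c(OC)cccc23)ccc1CC1(C)OCCO1 | intermediate
24 | 1-[2-hydroxy-3-(4,5-dimethoxy-2-methylnaphthalen-1-yl)-6-[(2-methyl-1,3-dioxolan-2-yl)methyl]phenyl]ethanone | CC(=O)c1c(O)c(-c2c(C)cc(OC)c3c(OC)cccc23)ccc1CC1(C)OCCO1 | intermediate
25 | 1-[2-methoxy-3-(4,5-dimethoxy-2-methylnaphthalen-1-yl)-6-[(2-methyl-1,3-dioxolan-2-yl)methyl]phenyl]ethanone | CC(=O)c1c(OC)c(-c2c(C)cc(OC)c3c(OC)cccc23)ccc1CC1(C)OCCO1 | intermediate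
26 | 1-[2-acetyl-3-methoxy-4-(4,5-dimethoxy-2-methylnaphthalen-1-yl)phenyl]propan-2-one | CC(=O)Cc1ccc(-c2c(C)cc(OC)c3c(OC)cccc23)c(OC)c1C(C)=O | intermediate
27 | 7-(4,5-dimethoxy-2-methylnaphthalen-1-yl)-8-methoxy-1,3-dimethylisoquinoline | COc1c(-c2c(C)cc(OC)c3c(OC)cccc23)ccc2cc(C)nc(C)c12 | target

Total step count: 11. Longest linear sequence: 9 steps (steps 1–6, then 9–11); steps 7 and 8 form the short convergent branch.

Steps most likely to fail

Step 9. The cycloaddition may be too slow. The naphthyl ring stands perpendicular to the diene and shields both faces, and the inward-pointing oxygen substituent on the acetal carbon penalises the s-cis conformer. On prolonged heating, silyl transfer to the enolisable ynone, protodesilylation of the ketene acetal and alkyne-to-allene isomerisation could take over.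

The fallback gives up ring construction and attaches the naphthyl group to a preformed benzene ring by cross-coupling. It sets out from 9 and comes back at 27.
- Bromine–lithium exchange on 9 (n-BuLi, THF, −78 °C), B(OMe)3 and aqueous acid should give (4,5-dimethoxy-2-methylnaphthalen-1-yl)boronic acid F1.
- Purchased 1-(2-hydroxy-6-methoxyphenyl)ethanone (CC(=O)c1c(O)cccc1OC) is brominated with NBS in MeCN para to the free hydroxyl to give 1-(3-bromo-6-hydroxy-2-methoxyphenyl)ethanone F2.
- Suzuki–Miyaura coupling of the two (Pd(OAc)2, SPhos, K3PO4, toluene–H2O, 90 °C) should give 1-[6-hydroxy-2-methoxy-3-(4,5-dimethoxy-2-methylnaphthalen-1-yl)phenyl]ethanone F3.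
- Tf2O and pyridine convert this into 2-acetyl-3-methoxy-4-(4,5-dimethoxy-2-methylnaphthalen-1-yl)phenyl trifluoromethanesulfonate F4.
- Sonogashira coupling with propyne (PdCl2(PPh3)2, CuI, Et3N, DMF) gives 1-[2-methoxy-3-(4,5-dimethoxy-2-methylnaphthalen-1-yl)-6-(prop-1-yn-1-yl)phenyl]ethanone F5.
- Heating with NH3 in MeOH in a sealed tube closes the pyridine ring by imine formation and 6-endo hydroamination of the alkyne, giving 27.

Step 5. Transmetalation and reductive elimination at the doubly flanked naphthyl carbon may be slow enough for protodemetalation, homocoupling or polymerisation of the bromoenoate to dominate. The fallback replaces cross-coupling by carbonyl addition and elimination. It sets out from 9 and comes back at 13. The naphthyllithium 11 made from 9 is added at −78 °C to excess methyl 2-oxobutanoate (CCC(=O)C(=O)OC), whose ketone is the most electrophilic site, to give methyl 2-hydroxy-2-(4,5-dimethoxy-2-methylnaphthalen-1-yl)butanoate F6. Acid-catalysed dehydration of this electron-rich tertiary benzylic alcohol (p-TsOH, toluene, reflux with water separation) should give 13 as an E/Z mixture, and both isomers lead to the same dienolate 14.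

Step 8. Release of the ynone may be accompanied by conjugate addition of the liberated amine. Base-induced alkyne-to-allene isomerisation with β-elimination opening of the dioxolane is a second risk. The fallback swaps direct acylation for addition followed by neutral oxidation. It sets out from 17 and comes back at 21. The acetylide 19 made from 17 is added to acetaldehyde at −78 °C to give 5-(2-methyl-1,3-dioxolan-2-yl)pent-3-yn-2-ol F7. This propargylic alcohol is then oxidised with MnO2 in CH2Cl2 at rt to 21.

Further compounds
F1 | step 9 | (4,5-dimethoxy-2-methylnaphthalen-1-yl)boronic acid | OB(O)c1c(C)cc(OC)c2c(OC)cccc12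
F2 | step 9 | 1-(3-bromo-6-hydroxy-2-methoxyphenyl)ethanone | CC(=O)c1c(O)ccc(Br)c1OC
F3 | step 9 | 1-[6-hydroxy-2-methoxy-3-(4,5-dimethoxy-2-methylnaphthalen-1-yl)phenyl]ethanone | CC(=O)c1c(O)ccc(-c2c(C)cc(OC)c3c(OC)cccc23)c1OC
F4 | step 9 | 2-acetyl-3-methoxy-4-(4,5-dimethoxy-2-methylnaphthalen-1-yl)phenyl trifluoromethanesulfonate | CC(=O)c1c(OS(=O)(=O)C(F)(F)F)ccc(-c2c(C)cc(OC)c3c(OC)cccc23)c1OC
F5 | step 9 | 1-[2-methoxy-3-(4,5-dimethoxy-2-methylnaphthalen-1-yl)-6-(prop-1-yn-1-yl)phenyl]ethanone | CC#Cc1ccc(-c2c(C)cc(OC)c3c(OC)cccc23)c(OC)c1C(C)=O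
F6 | step 5 | methyl 2-hydroxy-2-(4,5-dimethoxy-2-methylnaphthalen-1-yl)butanoate (racemic) | CCC(O)(C(=O)OC)c1c(C)cc(OC)c2c(OC)cccc12
F7 | step 8 | 5-(2-methyl-1,3-dioxolan-2-yl)pent-3-yn-2-ol (racemic) | CC(O)C#CCC1(C)OCCO1
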